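The benzoate ring is hexasubstituted, and its two adjacent carbon substituents, the ester at C1 and the 4-hydroxyphenethyl chain at C6, sit next to the C2 oxygen. Both bonds are cut together: a C1≡C6 aryne, polarised by the C2 oxygen, should take the alkyl Grignard carbon at C6, and the C1–Mg bond so formed is carboxylated, giving two C–C bonds in one flask. The aryne precursor is a fluorobenzene bearing both prenyl groups, two MOM ethers and one ring hydrogen between F and OMOM. It is assembled from 5-fluororesorcinol, the first prenyl group being placed between the oxygens through an aryl iodide so that no deprotonation has to choose between competing sites.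

Key step: step 7

Remark (numbering): C1–C6 denote the benzoate ring of the target (C1 bears the ester, C6 the phenethyl chain); MOM = methoxymethyl, prenyl = 3-methylbut-2-enyl.
Remark (site control): the bis(MOM) ether of 5-fluororesorcinol could be deprotonated either between the oxygens or next to fluorine. The route therefore fixes the first prenyl site through a C–I bond.
Remark (assumption): bicarbonate-buffered iodination of 5-fluororesorcinol is assumed to follow resorcinol and its 5-alkyl homologues and to go to the carbon between the hydroxyls.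

Step 1
Reactants: 1 5-fluorobenzene-1,3-diol
Product: 2 5-fluoro-2-iodobenzene-1,3-diol
Conditions: I2 (1.05 equiv), NaHCO3 (1.1 equiv), H2O, 0 °C to rt
Reagents that add atoms: iodine, II
Why: Electrophilic aromatic iodination of a resorcinol under bicarbonate buffer should go to the doubly ortho-activated carbon between the hydroxyls, and the absence of acid prevents migration of iodine to the position next to fluorine.

Step 2
Reactants: 2 5-fluoro-2-iodobenzene-1,3-diol
Product: 3 5-fluoro-2-iodo-1,3-bis(methoxymethoxy)benzene
Conditions: MOMCl (3 equiv), i-Pr2NEt (4 equiv), CH2Cl2, 0 °C to rt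
Reagents that add atoms: chloromethyl methyl ether (MOMCl), COCCl
Why: Base-mediated O-alkylation of both phenols (acetal protection); MOM is chosen because it directs the later lithiations, can chelate magnesium in the key step, and all MOM groups leave together at the end.

Step 3
Reactants: 3 5-fluoro-2-iodo-1,3-bis(methoxymethoxy)benzene; 4 prenyl bromide (1-bromo-3-methylbut-2-ene)
Product: 6 5-fluoro-1,3-bis(methoxymethoxy)-2-(3-methylbut-2-enyl)benzene, via arylmagnesium chloride 5 (not isolated)
Conditions: i-PrMgCl·LiCl (1.1 equiv), THF, −20 to 0 °C; then CuBr·SMe2 (10 mol %), 4 (1.3 equiv), −20 °C to rt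
Reagents that add atoms: none
Why: Iodine–magnesium exchange places the metal only on the former C–I carbon, where no ortho leaving group can be expelled, and copper-catalysed allylic substitution at the primary carbon of prenyl bromide (SN2 sense) should give the linear prenyl arene.

Step 4
Reactants: 6 5-fluoro-1,3-bis(methoxymethoxy)-2-(3-methylbut-2-enyl)benzene; 4 prenyl bromide
Product: 9 1-fluoro-3,5-bis(methoxymethoxy)-2,4-bis(3-methylbut-2-enyl)benzene, via ortho-fluoro aryllithium 7 (not isolated), via arylcopper 8 (not isolated)
Conditions: n-BuLi (1.05 equiv), THF, −78 °C; CuBr·SMe2 (1.1 equiv), −78 °C; 4 (1.5 equiv), −78 °C to rt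
Reagents that add atoms: none
Why: Directed ortho-lithiation can give only one aryllithium because the two remaining ring hydrogens of 6 are equivalent, each flanked by F and OMOM; transmetallation to copper at −78 °C, before LiF can be lost, gives an arylcopper that tolerates warming and alkylates prenyl bromide at its primary carbon.

Step 5
Reactants: 10 4-(2-bromoethyl)phenol
Product: 11 1-(2-bromoethyl)-4-(methoxymethoxy)benzene
Conditions: MOMCl (1.5 equiv), i-Pr2NEt (2 equiv), CH2Cl2, 0 °C to rt
Reagents that add atoms: chloromethyl methyl ether (MOMCl), COCCl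
Why: Acetal protection of the phenol by O-alkylation under a weak amine base, which avoids both E2 loss of HBr and cyclisation of a free phenoxide onto the bromoethyl chain.

Step 6
Reactants: 11 1-(2-bromoethyl)-4-(methoxymethoxy)benzene
Product: 12 2-[4-(methoxymethoxy)phenyl]ethylmagnesium bromide
Conditions: Mg turnings (2 equiv, activated by a crystal of I2), THF, slow addition, rt to 40 °C; titrated and used as the solution
Reagents that add atoms: magnesium, [Mg]
Why: Grignard formation by insertion of magnesium into the primary C–Br bond; slow addition at high dilution limits Wurtz coupling, and the aryl MOM ether is inert to the reagent.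

Step 7
Reactants: 9 1-fluoro-3,5-bis(methoxymethoxy)-2,4-bis(3-methylbut-2-enyl)benzene; 12 2-[4-(methoxymethoxy)phenyl]ethylmagnesium bromide; 13 carbon dioxide
Product: 17 2,4-bis(methoxymethoxy)-6-{2-[4-(methoxymethoxy)phenyl]ethyl}-3,5-bis(3-methylbut-2-enyl)benzoic acid, via ortho-fluoro aryllithium 14 (not isolated), via aryne 15 (not isolated), via arylmagnesium bromide 16 (not isolated)
Conditions: n-BuLi (1.05 equiv), THF, −78 °C, 1 h; 12 (3 equiv), −78 °C to rt; CO2 (dry gas), −20 °C to rt; cold 1 M HCl to pH 3
Reagents that add atoms: none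
Why: n-BuLi should remove the only ring hydrogen of 9, which lies between F and OMOM and is far more acidic at −78 °C than the allylic-benzylic CH2 groups; on warming, aryllithium 14 loses LiF to give the C1≡C6 aryne 15, the excess Grignard reagent 12 adds to it, and the arylmagnesium 16 is carboxylated by CO2. The closest known reaction type is the three-component aryne coupling of ortho-lithiated fluoro(dialkoxy)benzenes with Grignard reagents and CO2 (aryne carbomagnesiation with electrophilic trapping). No ring is closed and no stereocentre is created. The step needs regioselective addition at C6: the inductively withdrawing C2 OMOM group distorts the aryne so that C6, the terminus remote from oxygen, is the electrophilic carbon, and the developing C1 carbanion is stabilised by induction and Mg–O chelation; this bias has to outweigh the hindrance from the C5 prenyl group. Having 12 in excess before the mixture warms should keep the aryne from reacting with 14 or with a prenyl double bond (ene reaction), and because the carboxyl group appears last, no organometallic meets an ester.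

Step 8
Reactants: 17 2,4-bis(methoxymethoxy)-6-{2-[4-(methoxymethoxy)phenyl]ethyl}-3,5-bis(3-methylbut-2-enyl)benzoic acid
Product: 18 methyl 2,4-bis(methoxymethoxy)-6-{2-[4-(methoxymethoxy)phenyl]ethyl}-3,5-bis(3-methylbut-2-enyl)benzoate
Conditions: MeI (1.5 equiv), K2CO3 (2 equiv), DMF, rt
Reagents that add atoms: iodomethane, CI
Why: SN2 O-alkylation of the carboxylate esterifies the di-ortho-substituted acid without attack at its shielded carbonyl carbon and without acid, so MOM ethers and prenyl groups are untouched.

Step 9
Reactants: 18 methyl 2,4-bis(methoxymethoxy)-6-{2-[4-(methoxymethoxy)phenyl]ethyl}-3,5-bis(3-methylbut-2-enyl)benzoate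
Product: 19 methyl 2,4-dihydroxy-6-[2-(4-hydroxyphenyl)ethyl]-3,5-bis(3-methylbut-2-enyl)benzoate
Conditions: 3 M aq HCl, MeOH, rt
Reagents that add atoms: none
Why: Acid-catalysed acetal exchange with methanol should remove all three aryl MOM ethers as dimethoxymethane; dilute acid at room temperature is the usual way to unmask MOM-protected prenylphenols without closing chromans, and the methyl ester is inert in methanol.

Compound list
1 | 5-fluorobenzene-1,3-diol | Oc1cc(O)cc(F)c1 | starting material
2 | 5-fluoro-2-iodobenzene-1,3-diol | Oc1cc(F)cc(O)c1I | intermediate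
3 | 5-fluoro-2-iodo-1,3-bis(methoxymethoxy)benzene | COCOc1cc(F)cc(OCOC)c1I | intermediate
4 | prenyl bromide (1-bromo-3-methylbut-2-ene) | CC(C)=CCBr | starting material
5 | [4-fluoro-2,6-bis(methoxymethoxy)phenyl]magnesium chloride (not isolated) | COCOc1cc(F)cc(OCOC)c1[Mg]Cl | intermediate
6 | 5-fluoro-1,3-bis(methoxymethoxy)-2-(3-methylbut-2-enyl)benzene | COCOc1cc(F)cc(OCOC)c1CC=C(C)C | intermediate
7 | [2-fluoro-4,6-bis(methoxymethoxy)-5-(3-methylbut-2-enyl)phenyl]lithium (not isolated) | [Li]c1c(F)cc(OCOC)c(CC=C(C)C)c1OCOC | intermediate
8 | [2-fluoro-4,6-bis(methoxymethoxy)-5-(3-methylbut-2-enyl)phenyl]copper (not isolated) | [Cu]c1c(F)cc(OCOC)c(CC=C(C)C)c1OCOC | intermediate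
9 | 1-fluoro-3,5-bis(methoxymethoxy)-2,4-bis(3-methylbut-2-enyl)benzene | COCOc1cc(F)c(CC=C(C)C)c(OCOC)c1CC=C(C)C | intermediate
10 | 4-(2-bromoethyl)phenol | Oc1ccc(CCBr)cc1 | starting material
11 | 1-(2-bromoethyl)-4-(methoxymethoxy)benzene | COCOc1ccc(CCBr)cc1 | intermediate
12 | 2-[4-(methoxymethoxy)phenyl]ethylmagnesium bromide | COCOc1ccc(CC[Mg]Br)cc1 | intermediate
13 | carbon dioxide | O=C=O | starting material
14 | [2-fluoro-4,6-bis(methoxymethoxy)-3,5-bis(3-methylbut-2-enyl)phenyl]lithium (not isolated) | [Li]c1c(F)c(CC=C(C)C)c(OCOC)c(CC=C(C)C)c1OCOC | intermediate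
15 | 1,2-didehydro-3,5-bis(methoxymethoxy)-4,6-bis(3-methylbut-2-enyl)benzene, the C1≡C6 aryne (not isolated) | COCOC1=C(CC=C(C)C)C(OCOC)=C(CC=C(C)C)C#C1 | intermediate
16 | [2,4-bis(methoxymethoxy)-6-{2-[4-(methoxymethoxy)phenyl]ethyl}-3,5-bis(3-methylbut-2-enyl)phenyl]magnesium bromide (not isolated) | Br[Mg]c1c(OCOC)c(CC=C(C)C)c(OCOC)c(CC=C(C)C)c1CCc1ccc(OCOC)cc1 | intermediate
17 | 2,4-bis(methoxymethoxy)-6-{2-[4-(methoxymethoxy)phenyl]ethyl}-3,5-bis(3-methylbut-2-enyl)benzoic acid | OC(=O)c1c(OCOC)c(CC=C(C)C)c(OCOC)c(CC=C(C)C)c1CCc1ccc(OCOC)cc1 | intermediate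
18 | methyl 2,4-bis(methoxymethoxy)-6-{2-[4-(methoxymethoxy)phenyl]ethyl}-3,5-bis(3-methylbut-2-enyl)benzoate | COC(=O)c1c(OCOC)c(CC=C(C)C)c(OCOC)c(CC=C(C)C)c1CCc1ccc(OCOC)cc1 | intermediate
19 | methyl 2,4-dihydroxy-6-[2-(4-hydroxyphenyl)ethyl]-3,5-bis(3-methylbut-2-enyl)benzoate | COC(=O)c1c(O)c(CC=C(C)C)c(O)c(CC=C(C)C)c1CCc1ccc(O)cc1 | target

Total step count: 9. Longest linear sequence: 7 steps (steps 1, 2, 3, 4, 7, 8, 9); steps 5 and 6 form the side branch to the Grignard reagent.

Steps most likely to fail

1. Step 7. The Grignard carbon may add at the wrong aryne terminus, pushed to C1 by the C5 prenyl group. The aryne may also be consumed by aryllithium 14 or by an ene reaction with a prenyl double bond before the Grignard reagent adds. The fallback sets out from 9 and comes back at 17. Compound 9 is lithiated as before, but the aryllithium is quenched with CO2 at −78 °C, before LiF is lost, to give 2-fluoro-4,6-bis(methoxymethoxy)-3,5-bis(3-methylbut-2-enyl)benzoic acid F1. Treatment of F1 with excess 12 (THF, 0 °C to reflux) should then replace the ortho fluorine by carboxylate-assisted nucleophilic aromatic substitution. This addition–elimination is a known reaction of unprotected ortho-fluorobenzoic acids with organolithium and Grignard reagents. The position of fluorine then fixes the regiochemistry, and the product is 17.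

2. Step 1. Iodination may go para to a hydroxyl, next to fluorine, or run on to di-iodination. The fallback sets out from 1 and comes back at 6. It blocks both fluorine-flanked positions with bromine and then functionalises the only C–H left.
- Dibromination of 1 (NBS, 2 equiv, MeCN, 0 °C) para to each hydroxyl, the normal course for resorcinols, should give 4,6-dibromo-5-fluorobenzene-1,3-diol F2.
- MOMCl and i-Pr2NEt convert F2 into 1,3-dibromo-2-fluoro-4,6-bis(methoxymethoxy)benzene F3.
- The single ring hydrogen of F3, between the two OMOM groups, is magnesiated with TMPMgCl·LiCl (THF, 0 °C to rt), an amide base that causes neither bromine–metal exchange nor halogen migration. Prenylation with 4 under CuBr·SMe2 catalysis gives 1,3-dibromo-2-fluoro-4,6-bis(methoxymethoxy)-5-(3-methylbut-2-enyl)benzene F4.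
- Both bromines of F4 are removed by bromine–lithium exchange (t-BuLi, THF, −78 °C) and a methanol quench at −78 °C, which gives 6.

3. Step 9. Acid may cyclise an ortho-prenyl phenol to a 2,2-dimethylchroman, or cleavage of the MOM ether wedged between the two prenyl groups may stall. The fallback sets out from 18 and comes back at 19. It replaces protic solvolysis by a transprotection: TMSOTf and 2,2′-bipyridyl (CH2Cl2, 0 °C to rt) convert aryl MOM ethers into aryl trimethylsilyl ethers under buffered, non-protic conditions. This should give methyl 2,4-bis(trimethylsilyloxy)-6-{2-[4-(trimethylsilyloxy)phenyl]ethyl}-3,5-bis(3-methylbut-2-enyl)benzoate F5. Water at rt then hydrolyses F5 to 19.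

Further compounds
F1 | step 7 | 2-fluoro-4,6-bis(methoxymethoxy)-3,5-bis(3-methylbut-2-enyl)benzoic acid | OC(=O)c1c(F)c(CC=C(C)C)c(OCOC)c(CC=C(C)C)c1OCOC
F2 | step 1 | 4,6-dibromo-5-fluorobenzene-1,3-diol | Oc1cc(O)c(Br)c(F)c1Br
F3 | step 1 | 1,3-dibromo-2-fluoro-4,6-bis(methoxymethoxy)benzene | COCOc1cc(OCOC)c(Br)c(F)c1Br
F4 | step 1 | 1,3-dibromo-2-fluoro-4,6-bis(methoxymethoxy)-5-(3-methylbut-2-enyl)benzene | COCOc1c(CC=C(C)C)c(OCOC)c(Br)c(F)c1Br
F5 | step 9 | methyl 2,4-bis(trimethylsilyloxy)-6-{2-[4-(trimethylsilyloxy)phenyl]ethyl}-3,5-bis(3-methylbut-2-enyl)benzoate | COC(=O)c1c(O[Si](C)(C)C)c(CC=C(C)C)c(O[Si](C)(C)C)c(CC=C(C)C)c1CCc1ccc(O[Si](C)(C)C)cc1
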